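(The readings are simulated with constants of no real substance.)

The leftover of a run, the fraction of the charge not yet target, passes down a ladder of three rungs, each longer than the one before.

| setting | Thursday's | Tuesday's | flask |
|---|---|---|---|
| solid substrate | 0.17 M | 0.26 M | 0.12 M |
| enzyme | 0.02 mol% | 0.02 mol% | 0.02 mol% |
| remark | run made earlier | run made earlier |  |
| time |  |  | 4.0 d |

| run | time / d | target / % | solid substrate / % |
|---|---|---|---|
| Thursday's | 0.417 | 21.1 | 55.2 |
| Thursday's | 0.625 | 31.4 | 47.0 |
| Thursday's | 1.04 | 46.8 | 28.7 |
| Thursday's | 1.67 | 62.9 | 11.6 |
| Thursday's | 3.00 | 88.6 | 0 |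
| Thursday's | 5.00 | 97.7 | 0.7 |
| Tuesday's | 0.333 | 15.6 | 70.7 |
| Tuesday's | 0.833 | 34.0 | 53.1 |
| Tuesday's | 1.67 | 50.9 | 32.1 |
| Tuesday's | 2.50 | 68.0 | 15.0 |
| Tuesday's | 4.00 | 89.1 | 0 |
| Tuesday's | 5.00 | 96.6 | 2.5 |

(standard deviation of a reading: 1 percentage point)

- solid substrate is a solid; its amount is given per volume of the solution
- at the start none of the solid substrate is in solution

- target at 4.0 d, in percent of the solid substrate charged
- the change that raises the amount of target at 4.0 d, in percent of the solid substrate charged most ("none" if none brings more than 2 percentage points) (theta / gamma / epsilon / none)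
- amount of target at 4.0 d, in percent of the solid substrate charged, after theta

- theta: doubling the amount of enzyme, all else as stated
- gamma: doubling the solubility of the solid substrate, all else as stated
- epsilon: doubling the dissolution coefficient of the solid substrate, all else as stated

On the shortest rung the solution fills. Charge minus solid minus target is 0.0403 M in Thursday's run at 0.417 d and 0.0417 M at 1.04 d. Carried to the flask, that dissolved amount is a share of its charge:

s = 34.7%

On the second rung solid feeds the solution while target grows along a bending course, so only a mean rate is read, from the first reading to the fourth: 0.0567 M d⁻¹ in Thursday's run and 0.0629 M d⁻¹ in Tuesday's. Tuesday's run has 1.53 times the enzyme but 1.11 times the rate. The mean of the two, taken for the flask, is 0.498 d⁻¹ of its charge, so its solid lasts about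

t_gone = 1.31 d

The third rung is the tail, 2.69 d long. The tail constant, the first-order constant at which the leftover falls once the solid is gone, reads 0.800 d⁻¹ from Thursday's run, through a scatter of 1 percentage point. This reckoning carries it to the flask unchanged:

leftover = s × exp(−0.800 d⁻¹ × 2.69 d) = 4.03%, so target is 96.0%

The forecast differs, with 90%, theta as the best change, and 97.5% after it: “Conversion is the slow step.” The two part on the tail, where the forecast scales its constant to 0.55 per day.

The flask gives 95.2%; theta adds 4.5 points and reaches 99.7%. Half of the dissolving up to the asked time is done by 0.291 d, earlier than half of the conversion at 0.929 d, and from 2.00 d to 4.00 d the leftover, dissolved starting material, falls from 21.4% to 4.83%, a constant of 0.744 d⁻¹ beside the 0.800 d⁻¹ carried over.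

    starting material + enzyme → target + enzyme, rate k1*[starting material]*[enzyme]/(1 + ([starting material]/Km1) + ([target]/Kp1)) (0.290 M, 31.0 mM, k = 5800 M⁻¹ h⁻¹)
    solid substrate ⇌ starting material, rate k2*(cs2 - [starting material]) while solid is left; crystals form when [starting material] > cs2 (solubility = 45.0 mM, k = 0.610 h⁻¹)

For the neighbour, the same charge stopped at 40 h, the tail constant gives target 73.9%; that flask holds 71.8%.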